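**Remarks on the chemistry (assumptions)**
- The SMILES string is read as the all-(−)-epicatechin trimer epicatechin-(4β→6)-epicatechin-(4β→6)-epicatechin (eight stereocentres; C2/C3 cis and C3/C4 trans in the upper and middle units).
- For open-chain intermediates the locants C2, C3, C4, C4a, C5 … C8a are those the atoms will have in the middle flavan unit.
- Poly-L-leucine is assumed to epoxidise chalcone 20 with the same facial sense as simple chalcones, giving the (2R,3S) epoxide 21.

## Analysis of the target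

Target 40 consists of three flavan-3-ol units, each a chroman (ring A fused to pyran ring C) with a catechol ring B on C2, joined by two C4–C6 bonds. It has eight stereocentres: C2 and C3 of every unit are (2R,3R) with aryl and hydroxyl cis, and C4 of the upper and of the middle unit carries the next unit trans to its 3-hydroxyl (4β). Twelve phenolic and three secondary hydroxyls are present; the free phenols are sensitive to air and base, and both interflavan bonds are benzylic to a phloroglucinol ring and are cleaved by acid. The difficulty is as much regiochemical as stereochemical: a flavan C4 cation prefers C8 of its partner, so each 4→6 bond has to be forced, and the middle unit must serve as nucleophile at C6 and electrophile at C4 without oligomerising. The strategy rests on ring A of the middle unit, a pentasubstituted phloroglucinol in which C4a carries C4, C5 an oxygen, C6 the C4 of the upper unit, C7 an oxygen, C8 hydrogen and C8a the ring oxygen O1. A cyclobutenone–siloxyalkyne benzannulation writes exactly this alternation: C5/C6 from a ketene unit on the upper flavan, C7/C8 from an alkoxyalkyne, and C4a/C8a from a siloxyalkyne that already carries C4, C3, C2 and the lower unit.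

## Retrosynthetic reasoning

**40 ⇒ 39.** All fifteen hydroxyls are masked as benzyl ethers and C8 of the lower unit carries bromine. One neutral hydrogenolysis removes all sixteen groups, which matters because the interflavan bonds would not tolerate acidic or strongly basic unmasking.

**39 ⇒ 38.** Ring C of the middle unit is cut at O1–C2. C2 is a benzylic carbinol and O1 a phenol, so the forward step is an invertive Mitsunobu closure; inversion is what turns an anti C2/C3 diol pattern into the 2,3-cis flavan. C2 in 38 therefore has the configuration opposite to the target.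

**38 ⇒ 37 ⇒ 36.** O5 and O8a both flank C4a, and either could close a six-membered ring onto C2. Phenol 36 has O5 free and O8a silylated, so O5 is benzylated (37) before fluoride frees O8a and the C2 hydroxyl (38).

**36 ⇒ 15 + 31 (key disconnection).** Ring A of the middle unit is cut at C4a–C5, C8–C8a and C5–C6, giving cyclobutenone 15 on the upper unit and siloxyalkyne 31 carrying C4, C3, C2 and the lower unit. Cutting here, not at the interflavan bond, means the upper unit sits at C6 by construction and not by competition with C8. It also joins two halves of similar size without acid near either C4 centre, and delivers the three ring A oxygens in three different states.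

**15 ⇒ 7 + 12; 12 ⇒ 10 ⇒ 8 + 9.** The cyclobutenone comes from [2+2] addition of the ketene of acid 7 to benzyl ethynyl ether 12, made from benzyl alcohol 8 and trichloroethylene 9 via dichlorovinyl ether 10. The benzyl group is brought in on the ynol ether because re-etherifying a 3-alkoxy-4-alkylcyclobutenone would pass through the 2-alkylcyclobutane-1,3-dione. Its enol ether forms with the double bond next to the substituent, and that isomer would send the upper unit to C8 in the benzannulation.

**7 ⇒ 6 ⇒ 4 + 5; 4 ⇒ 3 ⇒ 2 ⇒ 1.** The C4–CH2 bond is cut back to the C4 cation of a 2,3-cis flavan and silyl ketene acetal 5. Attack on such cations is reliably trans to the 3-oxygen, so the 4β centre is set where flavan chemistry is at its best. Ether 4 comes from benzylic oxidation of perbenzylated epicatechin 3, which is also the source of the lower unit.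

**31 ⇒ 28 ⇒ 27 ⇒ 26.** The ynol ether oxygen is introduced last, by oxidising the lithium acetylide of terminal alkyne 28 and silylating the ynolate. This keeps the sensitive siloxyalkyne out of all earlier steps. Alkyne 28 comes from 26 by O3-benzylation (27) and C-desilylation.

**26 ⇒ 23 + 24.** The C4–alkynyl bond is cut to trans-epoxide 23 and ethynyltrimethylsilane 24. Opening at the benzylic C4 with inversion ties the configuration of C4 to that of C3, and leaves O3 as the only free hydroxyl, ready for benzylation.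

**23 ⇒ 22 ⇒ 21 ⇒ 20.** C2 comes from chelation-controlled reduction of epoxy ketone 21, which gives the anti arrangement the later inversion needs. C3 and C4 come from asymmetric nucleophilic epoxidation of chalcone 20.

**20 ⇒ 17 + 19; 17 ⇒ 16 ⇒ 3; 19 ⇒ 18.** The enone is cut by a Claisen–Schmidt condensation to aldehyde 17 and acetophenone 19 (from 18). The formyl carbon, which becomes C4 of the middle unit, is placed on C6 of the lower unit after C8 has been blocked with bromine (16). The lower unit's 4→6 attachment is thus fixed by a blocking group that the final hydrogenolysis removes.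

## Alternatives that were turned down

**Alternative 1:** The disconnection is at C4–C4a of both the middle and the upper unit, so both rings C are closed last from an open chain whose O1–C2 aryl ether bonds and two trans C3–C4 epoxides are in place. In the forward key step a boron Lewis acid opens each epoxide and the ether-linked 3,5-dioxygenated arene attacks C4 through an ortho carbon, giving trimer A1 with free C3 hydroxyls on the upper and middle units.
- For it: two rings and two C–C bonds form at once. The 3,4-trans relationship follows from anti opening of a trans-epoxide within a forming ring, a firmer stereochemical argument than the open-chain substitution at C4 in the chosen route (step 16). Every reaction type is classical.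
- Against it: each epoxide C4 is benzylic to a 2,4,6-trioxygenated arene, so under Lewis acid it can ionise before the arene arrives, which puts the stereospecificity at risk and invites 1,2-shifts. The arene that becomes middle ring A has two electronically similar ortho carbons, and closure through the wrong one gives the 4→8-type fusion, so the target's regiochemical problem reappears inside the key step. The chain carries six stereocentres, two of them benzylic aryl ethers, and needs at least as many steps as 15 and 31 together.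
- Comparison: the benzannulation fixes the 4→6 pattern by the polarity of its partners, runs without acid, and keeps both C4 centres out of cationic chemistry at the convergent stage.

**Alternative 2:** The disconnection removes ring A of the lower unit (C4a–C5 and C7–C8, closed by a double Claisen condensation) from an upper–middle dimer bearing a malonate residue on C4 of the middle unit. With a methoxide base the malonate condenses twice with the dianion of dimethyl 3-oxoglutarate A3 to give phloroglucinol diester A2.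
- For it: the ring-forming reaction is a cheap, ionic, well-understood phloroglucinol synthesis. On robustness of the ring construction itself it is stronger than the chosen benzannulation, whose substitution pattern and fragment size are untried.
- Against it: it builds the ring that poses no regiochemical problem. The upper-to-middle 4→6 bond must still be made beforehand by Lewis-acid coupling with blocking groups. After A2 the whole lower ring C, with C2, C3 and ring B, must be built on a free trihydroxyisophthalate, and two ester groups must be hydrolysed and decarboxylated next to acid-labile interflavan bonds; this is about eight steps against four after the chosen key step. The malonate anion is β to the C3 benzyloxy group of the middle unit, so E1cB loss of the C3 oxygen competes under methoxide.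
- Comparison: the chosen strategy takes the lower unit intact from the chiral pool and spends its ring construction where the regiochemical difficulty lies.

**Alternative 3:** The disconnection is at C3–C4 and O1–C2 of the middle ring C. An ortho-hydroxybenzhydrol, whose carbinol carbon is C4 and already bears the lower unit, is joined to benzyloxyacetaldehyde A5. With a chiral diarylprolinol silyl ether and a weak acid, the benzhydrol gives an ortho-quinone methide, the enamine of A5 attacks C4, and hemiacetal closure gives lactol A4 with trans C3 benzyloxy and C4 aryl groups.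
- For it: C3 and C4 are set together under catalyst control in one mild step. On this point it is stronger than the chosen route, where C3 comes from an epoxidation and C4 from a substitution that must invert.
- Against it: C2 of A4 still lacks ring B, and adding an aryl nucleophile to the derived oxocarbenium ion needs a Lewis acid and has no assured 2,3-cis selectivity. The quinone methide can form from either phenol flanking C4a (O5 or O8a), and the wrong one gives the 4→8-type isomer. The substrate therefore needs the differentiated, C6-linked pentasubstituted ring A, which is the hard part of the molecule and is left to classical coupling. A quinone methide stabilised by the electron-rich lower-unit aryl group is also a weak electrophile.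
- Comparison: the chosen strategy supplies ring A with O5 and O8a already told apart and ring B already on C2.

Key step: step 20

## Steps

Step 1
Reactants: 1 (−)-epicatechin
Product: 2 5,7,3',4'-tetra-O-benzyl-(−)-epicatechin
Conditions: BnBr (4.4 equiv), K2CO3, DMF, argon, 0 °C to rt
Reagents that add atoms: benzyl bromide, BrCc1ccccc1
Why: Williamson etherification of the four phenols; carbonate is too weak to deprotonate the 3-hydroxyl or to open ring C, so C2 and C3 are untouched.

Step 2
Reactants: 2 5,7,3',4'-tetra-O-benzyl-(−)-epicatechin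
Product: 3 3,5,7,3',4'-penta-O-benzyl-(−)-epicatechin
Conditions: NaH, BnBr, Bu4NI, DMF, 0 °C to rt
Reagents that add atoms: benzyl bromide, BrCc1ccccc1
Why: Williamson etherification of the secondary alkoxide; with all phenols capped there is no quinone methide pathway for epimerisation at C2.

Step 3
Reactants: 3 3,5,7,3',4'-penta-O-benzyl-(−)-epicatechin
Product: 4 (4β)-4-(2-ethoxyethoxy)-3,5,7,3',4'-penta-O-benzylepicatechin
Conditions: DDQ, 2-ethoxyethanol, CH2Cl2, rt
Reagents that add atoms: 2-ethoxyethanol, CCOCCO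
Why: Benzylic oxidation: DDQ abstracts hydride from C4–H, which is activated by ring A, and the cation is trapped by the alcohol on the β face, trans to the 3-benzyloxy group.

Step 4
Reactants: 4 (4β)-4-(2-ethoxyethoxy)-3,5,7,3',4'-penta-O-benzylepicatechin; 5 1-(tert-butyldimethylsilyloxy)-1-methoxyethene
Product: 6 methyl 2-[(4β)-3,5,7,3',4'-penta-O-benzylepicatechin-4-yl]acetate
Conditions: Me3SiOTf (0.2 equiv), CH2Cl2, −78 to −40 °C
Reagents that add atoms: none
Why: Mukaiyama-type SN1 alkylation: the silyl triflate ionises the C4 ether and the silyl ketene acetal attacks the C4 cation trans to the 3-benzyloxy group, the general course for 2,3-cis flavans, which sets the 4β centre of the upper unit.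

Step 5
Reactants: 6 methyl 2-[(4β)-3,5,7,3',4'-penta-O-benzylepicatechin-4-yl]acetate
Product: 7 2-[(4β)-3,5,7,3',4'-penta-O-benzylepicatechin-4-yl]acetic acid
Conditions: LiOH, THF/MeOH/H2O, 40 °C; then 1 M HCl to pH 3
Reagents that add atoms: lithium hydroxide, [Li+].[OH-]
Why: Ester saponification; C4 bears a carbon substituent and no leaving group, so the flavan is stable to hydroxide and to the brief acidification.

Step 6
Reactants: 8 benzyl alcohol; 9 trichloroethylene
Product: 10 benzyl (E)-1,2-dichlorovinyl ether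
Conditions: KH, THF, 0 °C; then 9, −40 °C to rt
Reagents that add atoms: none
Why: The alkoxide eliminates HCl from trichloroethylene and adds to the resulting dichloroacetylene (addition–elimination), the standard entry to 1,2-dichlorovinyl ethers.

Step 7
Reactants: 10 benzyl (E)-1,2-dichlorovinyl ether
Product: 12 benzyl ethynyl ether, via lithium benzyloxyacetylide 11 (not isolated)
Conditions: n-BuLi (2.3 equiv), Et2O, −78 °C; then MeOH, −78 °C; cold work-up, solution kept below 0 °C and used at once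
Reagents that add atoms: none
Why: Two equivalents of n-BuLi effect elimination of HCl and chlorine–lithium exchange to the acetylide, which is protonated (dichlorovinyl ether route to alkynyl ethers); the ether is kept cold because benzyl alkynyl ethers rearrange sigmatropically on warming.

Step 8
Reactants: 7 2-[(4β)-3,5,7,3',4'-penta-O-benzylepicatechin-4-yl]acetic acid; 12 benzyl ethynyl ether
Product: 15 3-benzyloxy-4-[(4β)-3,5,7,3',4'-penta-O-benzylepicatechin-4-yl]cyclobut-2-enone (fragment 1; both epimers at the ring sp3 carbon), via acid chloride 13 (not isolated), via ketene 14 (not isolated)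
Conditions: (COCl)2, DMF (cat.), CH2Cl2, 0 °C to rt, evaporate; then 12 (3 equiv), Et3N added slowly, CH2Cl2, 0 °C to rt
Reagents that add atoms: none
Why: Ketene–alkoxyalkyne [2+2] cycloaddition: Et3N dehydrochlorinates 13 to aldoketene 14, whose carbonyl carbon bonds to the unsubstituted carbon of the ynol ether, placing benzyloxy at C3 and the flavan at C4 directly. The ring sp3 centre forms as both epimers, which does not matter because it becomes aromatic C6.

Step 9
Reactants: 3 3,5,7,3',4'-penta-O-benzyl-(−)-epicatechin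
Product: 16 8-bromo-3,5,7,3',4'-penta-O-benzylepicatechin
Conditions: NBS, CH2Cl2, −78 to 0 °C
Reagents that add atoms: N-bromosuccinimide, O=C1CCC(=O)N1Br
Why: Electrophilic aromatic bromination at C8, the more nucleophilic position of ring A in benzylated flavan-3-ols, which leaves C6 as the only free ring A carbon.

Step 10
Reactants: 16 8-bromo-3,5,7,3',4'-penta-O-benzylepicatechin
Product: 17 8-bromo-3,5,7,3',4'-penta-O-benzylepicatechin-6-carbaldehyde
Conditions: POCl3, DMF, ClCH2CH2Cl, 0 to 60 °C; then H2O (NaOAc buffer)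
Reagents that add atoms: N,N-dimethylformamide, CN(C)C=O; water, O
Why: Vilsmeier–Haack formylation at C6, which is activated by two ortho and one para oxygen; ring B is much less electron-rich and is not attacked.

Step 11
Reactants: 18 3',4'-dihydroxyacetophenone
Product: 19 3',4'-bis(benzyloxy)acetophenone
Conditions: BnBr, K2CO3, DMF, 60 °C
Reagents that add atoms: benzyl bromide, BrCc1ccccc1
Why: Williamson etherification of the catechol.

Step 12
Reactants: 17 8-bromo-3,5,7,3',4'-penta-O-benzylepicatechin-6-carbaldehyde; 19 3',4'-bis(benzyloxy)acetophenone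
Product: 20 (E)-1-[3,4-bis(benzyloxy)phenyl]-3-(8-bromo-3,5,7,3',4'-penta-O-benzylepicatechin-6-yl)prop-2-en-1-one
Conditions: KOH, EtOH/THF, rt
Reagents that add atoms: none
Why: Claisen–Schmidt condensation of a non-enolisable 2,6-dialkoxybenzaldehyde with a methyl ketone; dehydration gives the (E)-enone, and the capped flavan is inert to hydroxide.

Step 13
Reactants: 20 (E)-1-[3,4-bis(benzyloxy)phenyl]-3-(8-bromo-3,5,7,3',4'-penta-O-benzylepicatechin-6-yl)prop-2-en-1-one
Product: 21 (2R,3S)-1-[3,4-bis(benzyloxy)phenyl]-3-(8-bromo-3,5,7,3',4'-penta-O-benzylepicatechin-6-yl)-2,3-epoxypropan-1-one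
Conditions: poly-L-leucine, urea·H2O2, DBU, THF, rt; product handled on base-washed silica
Reagents that add atoms: hydrogen peroxide (as its urea adduct), OO
Why: Juliá–Colonna epoxidation: the helical polypeptide directs conjugate addition of hydroperoxide to one enone face and ring closure gives the trans epoxide, (2R,3S) as for simple chalcones; this sets C3 of the middle unit, and the non-aqueous conditions spare the acid-sensitive epoxide.

Step 14
Reactants: 21 (2R,3S)-1-[3,4-bis(benzyloxy)phenyl]-3-(8-bromo-3,5,7,3',4'-penta-O-benzylepicatechin-6-yl)-2,3-epoxypropan-1-one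
Product: 22 (1S,2S,3S)-1-[3,4-bis(benzyloxy)phenyl]-3-(8-bromo-3,5,7,3',4'-penta-O-benzylepicatechin-6-yl)-2,3-epoxypropan-1-ol
Conditions: Zn(BH4)2, Et2O/CH2Cl2, −78 to −40 °C; aq. NH4Cl
Reagents that add atoms: none
Why: Chelation-controlled reduction: zinc bridges the carbonyl and epoxide oxygens and hydride adds to the face away from the epoxide carbon, giving the anti epoxy alcohol; C2 thus has the configuration opposite to the target, as the invertive ring closure requires.

Step 15
Reactants: 22 (1S,2S,3S)-1-[3,4-bis(benzyloxy)phenyl]-3-(8-bromo-3,5,7,3',4'-penta-O-benzylepicatechin-6-yl)-2,3-epoxypropan-1-ol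
Product: 23 (1S,2R,3S)-1-[3,4-bis(benzyloxy)phenyl]-3-(8-bromo-3,5,7,3',4'-penta-O-benzylepicatechin-6-yl)-1-(tert-butyldimethylsilyloxy)-2,3-epoxypropane
Conditions: t-BuMe2SiCl, imidazole, DMF, 0 °C to rt
Reagents that add atoms: tert-butyldimethylsilyl chloride, CC(C)(C)[Si](C)(C)Cl
Why: Silylation under imidazole avoids both a free alkoxide (Payne rearrangement) and a Lewis acid (epoxide ionisation); the descriptor at C2 of the chain changes only through the CIP rules.

Step 16
Reactants: 23 (1S,2R,3S)-1-[3,4-bis(benzyloxy)phenyl]-3-(8-bromo-3,5,7,3',4'-penta-O-benzylepicatechin-6-yl)-1-(tert-butyldimethylsilyloxy)-2,3-epoxypropane; 24 ethynyltrimethylsilane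
Product: 26 (1S,2R,3S)-1-[3,4-bis(benzyloxy)phenyl]-3-(8-bromo-3,5,7,3',4'-penta-O-benzylepicatechin-6-yl)-1-(tert-butyldimethylsilyloxy)-5-(trimethylsilyl)pent-4-yn-2-ol, via lithium trimethylsilylacetylide 25 (not isolated)
Conditions: 24 (slight excess over n-BuLi), n-BuLi, THF, −78 °C; then 23, BF3·OEt2, −78 °C
Reagents that add atoms: none
Why: Yamaguchi–Hirao-type epoxide alkynylation: BF3 activates the epoxide and the acetylide attacks benzylic C4, the carbon best able to bear positive charge, opposite the departing oxygen. Inversion at C4 of the trans-epoxide places the lower-unit aryl group in the relationship to O3 that becomes 3,4-trans in the flavan, and O3 is left as the only free hydroxyl.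

Step 17
Reactants: 26 (1S,2R,3S)-1-[3,4-bis(benzyloxy)phenyl]-3-(8-bromo-3,5,7,3',4'-penta-O-benzylepicatechin-6-yl)-1-(tert-butyldimethylsilyloxy)-5-(trimethylsilyl)pent-4-yn-2-ol
Product: 27 (1S,2R,3S)-2-benzyloxy-1-[3,4-bis(benzyloxy)phenyl]-3-(8-bromo-3,5,7,3',4'-penta-O-benzylepicatechin-6-yl)-1-(tert-butyldimethylsilyloxy)-5-(trimethylsilyl)pent-4-yne
Conditions: 2-benzyloxy-1-methylpyridinium triflate, MgO, PhCF3, 85 °C
Reagents that add atoms: 2-benzyloxy-1-methylpyridinium triflate, C[n+]1ccccc1OCc1ccccc1.[O-]S(=O)(=O)C(F)(F)F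
Why: Benzyl transfer under neutral conditions: no alkoxide is formed, so the neighbouring silyl group cannot migrate from O2 to O3, and the hindered secondary alcohol is benzylated by the thermally released benzyl electrophile.

Step 18
Reactants: 27 (1S,2R,3S)-2-benzyloxy-1-[3,4-bis(benzyloxy)phenyl]-3-(8-bromo-3,5,7,3',4'-penta-O-benzylepicatechin-6-yl)-1-(tert-butyldimethylsilyloxy)-5-(trimethylsilyl)pent-4-yne
Product: 28 (1S,2R,3R)-2-benzyloxy-1-[3,4-bis(benzyloxy)phenyl]-3-(8-bromo-3,5,7,3',4'-penta-O-benzylepicatechin-6-yl)-1-(tert-butyldimethylsilyloxy)pent-4-yne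
Conditions: K2CO3, MeOH/THF, rt
Reagents that add atoms: none
Why: Methanolysis of the alkynyl C–Si bond; the silyl ether on oxygen and all stereocentres are unaffected (the C4 descriptor changes only through the CIP rules).

Step 19
Reactants: 28 (1S,2R,3R)-2-benzyloxy-1-[3,4-bis(benzyloxy)phenyl]-3-(8-bromo-3,5,7,3',4'-penta-O-benzylepicatechin-6-yl)-1-(tert-butyldimethylsilyloxy)pent-4-yne
Product: 31 (1S,2R,3R)-2-benzyloxy-1-[3,4-bis(benzyloxy)phenyl]-3-(8-bromo-3,5,7,3',4'-penta-O-benzylepicatechin-6-yl)-1-(tert-butyldimethylsilyloxy)-5-(triisopropylsilyloxy)pent-4-yne (fragment 2), via lithium acetylide 29 (not isolated), via lithium ynolate 30 (not isolated)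
Conditions: LiN(SiMe3)2, THF, −78 °C; t-BuOOLi (from t-BuOOH and LiN(SiMe3)2), −78 to 0 °C; i-Pr3SiOTf, −78 to 0 °C
Reagents that add atoms: tert-butyl hydroperoxide, CC(C)(C)OO; triisopropylsilyl triflate, CC(C)[Si](C(C)C)(C(C)C)OS(=O)(=O)C(F)(F)F
Why: Acetylide oxidation–silylation: the acetylide carbon attacks the electrophilic oxygen of t-BuOOLi to give the ynolate, which the bulky silyl triflate captures on oxygen; the amide base is used in place of an alkyllithium so that the aryl bromide is not exchanged.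

Step 20
Reactants: 15 3-benzyloxy-4-[(4β)-3,5,7,3',4'-penta-O-benzylepicatechin-4-yl]cyclobut-2-enone (fragment 1); 31 triisopropylsilyl ynol ether (fragment 2)
Product: 36 middle ring A phenol (O5 free; O7 benzyl; O8a triisopropylsilyl; upper unit on C6; C4 chain on C4a; ring C open), via vinylketene 32 (not isolated), via alkenylcyclobutenone 33 (not isolated), via dienylketene 34 (not isolated), via cyclohexadienone 35 (not isolated)
Conditions: 15 (1.3 equiv), toluene (degassed), 80 then 110 °C, sealed tube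
Reagents that add atoms: none
Why: Danheiser benzannulation: on heating, 15 undergoes four-electron electrocyclic opening to vinylketene 32 with the flavan substituent turning outward. The ketene carbonyl carbon of 32 bonds to the nucleophilic β-carbon of siloxyalkyne 31 and the ketene α-carbon to the oxygen-bearing carbon in a [2+2] cycloaddition, giving alkenylcyclobutenone 33 (bonds C4a–C5 and C8–C8a). Reversible four-electron opening of 33 gives dienylketene 34, and the rotamer with the alkenyl group turned inward closes ring A by a thermal disrotatory six-electron electrocyclisation (bond C5–C6) to cyclohexadienone 35, which tautomerises to phenol 36. The closest precedent is the benzannulation of alkyl-substituted cyclobutenones with triisopropylsilyl ynol ethers to resorcinol monosilyl ethers; a 3-alkoxy-4-alkylcyclobutenone and partners of this size are untried. No stereocentre is formed: the sp3 ring carbon of 15 and the transient sp3 carbons of 33 and 35 end as aromatic carbons, and C2, C3, C4 of both fragments are untouched because no acid, base or cation is present. The step needs only regioselectivity, and this is fixed by polarity: the electrophilic ketene carbon (future C5) bonds to the alkyne carbon remote from oxygen (future C4a), which puts the upper unit para to the silyloxy carbon C8a and leaves O5 free, O7 benzylated and O8a silylated.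

Step 21
Reactants: 36 middle ring A phenol
Product: 37 O5-benzyl ether of 36
Conditions: BnBr, NaH, Bu4NI, THF/DMF, 0 °C to rt
Reagents that add atoms: benzyl bromide, BrCc1ccccc1
Why: Williamson etherification of the hindered phenoxide; capping O5 now ensures that only O8a can later close ring C, and anhydrous NaH leaves the aryl silyl ether intact.

Step 22
Reactants: 37 O5-benzyl ether of 36
Product: 38 seco-trimer with free C8a phenol and free C2 hydroxyl
Conditions: Bu4NF, THF, argon, 0 °C to rt
Reagents that add atoms: none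
Why: Fluoride cleaves both the aryl triisopropylsilyl ether and the secondary tert-butyldimethylsilyl ether; benzyl ethers, the aryl bromide and all stereocentres are inert.

Step 23
Reactants: 38 seco-trimer with free C8a phenol and free C2 hydroxyl
Product: 39 [3,5,7,3',4'-penta-O-benzylepicatechin]-(4β→6)-[3,5,7,3',4'-penta-O-benzylepicatechin]-(4β→6)-[8-bromo-3,5,7,3',4'-penta-O-benzylepicatechin]
Conditions: PPh3, DIAD, THF, 0 °C to rt, high dilution
Reagents that add atoms: none
Why: Intramolecular Mitsunobu etherification: the benzylic C2 alcohol is activated as its oxyphosphonium salt and displaced by the C8a phenoxide in a 6-exo-tet SN2 closure with inversion, converting the anti C2/C3 arrangement into the 2,3-cis flavan (2R); O5 and O3 are benzylated and cannot compete.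

Step 24
Reactants: 39 protected 8-bromo trimer
Product: 40 epicatechin-(4β→6)-epicatechin-(4β→6)-epicatechin
Conditions: H2 (1 atm), Pd(OH)2 on carbon, Et3N, THF/MeOH/H2O, rt
Reagents that add atoms: none
Why: Catalytic hydrogenolysis cleaves the fifteen benzyl ethers and the aryl C–Br bond in one neutral operation; Et3N takes up the HBr so that the acid-labile interflavan bonds are not exposed, and no stereocentre is involved.

## Compound list

1 | (−)-epicatechin | O[C@@H]1Cc2c(O)cc(O)cc2O[C@@H]1c1ccc(O)c(O)c1 | starting material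
2 | 5,7,3',4'-tetra-O-benzyl-(−)-epicatechin | c9ccccc9COc1cc(OCc9ccccc9)c2c(c1)O[C@H](c8ccc(OCc9ccccc9)c(OCc9ccccc9)c8)[C@H](O)C2 | intermediate
3 | 3,5,7,3',4'-penta-O-benzyl-(−)-epicatechin | c9ccccc9COc1cc(OCc9ccccc9)c2c(c1)O[C@H](c8ccc(OCc9ccccc9)c(OCc9ccccc9)c8)[C@H](OCc9ccccc9)C2 | intermediate
4 | (4β)-4-(2-ethoxyethoxy)-3,5,7,3',4'-penta-O-benzylepicatechin | c9ccccc9COc1cc(OCc9ccccc9)c2c(c1)O[C@H](c8ccc(OCc9ccccc9)c(OCc9ccccc9)c8)[C@H](OCc9ccccc9)[C@H]2OCCOCC | intermediate
5 | 1-(tert-butyldimethylsilyloxy)-1-methoxyethene | C=C(OC)O[Si](C)(C)C(C)(C)C | starting material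
6 | methyl 2-[(4β)-3,5,7,3',4'-penta-O-benzylepicatechin-4-yl]acetate | c9ccccc9COc1cc(OCc9ccccc9)c2c(c1)O[C@H](c8ccc(OCc9ccccc9)c(OCc9ccccc9)c8)[C@H](OCc9ccccc9)[C@H]2CC(=O)OC | intermediate
7 | 2-[(4β)-3,5,7,3',4'-penta-O-benzylepicatechin-4-yl]acetic acid | c9ccccc9COc1cc(OCc9ccccc9)c2c(c1)O[C@H](c8ccc(OCc9ccccc9)c(OCc9ccccc9)c8)[C@H](OCc9ccccc9)[C@H]2CC(=O)O | intermediate
8 | benzyl alcohol | OCc1ccccc1 | starting material
9 | trichloroethylene | ClC=C(Cl)Cl | starting material
10 | benzyl (E)-1,2-dichlorovinyl ether | Cl/C=C(/Cl)OCc1ccccc1 | intermediate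
11 | lithium benzyloxyacetylide | [Li]C#COCc1ccccc1 | intermediate
12 | benzyl ethynyl ether | C#COCc1ccccc1 | intermediate
13 | 2-[(4β)-3,5,7,3',4'-penta-O-benzylepicatechin-4-yl]acetyl chloride | c9ccccc9COc1cc(OCc9ccccc9)c2c(c1)O[C@H](c8ccc(OCc9ccccc9)c(OCc9ccccc9)c8)[C@H](OCc9ccccc9)[C@H]2CC(=O)Cl | intermediate
14 | [(4β)-3,5,7,3',4'-penta-O-benzylepicatechin-4-yl]ketene | c9ccccc9COc1cc(OCc9ccccc9)c2c(c1)O[C@H](c8ccc(OCc9ccccc9)c(OCc9ccccc9)c8)[C@H](OCc9ccccc9)[C@H]2C=C=O | intermediate
15 | 3-benzyloxy-4-[(4β)-3,5,7,3',4'-penta-O-benzylepicatechin-4-yl]cyclobut-2-enone (fragment 1; both epimers at the ring sp3 carbon) | c9ccccc9COc1cc(OCc9ccccc9)c2c(c1)O[C@H](c8ccc(OCc9ccccc9)c(OCc9ccccc9)c8)[C@H](OCc9ccccc9)[C@H]2C7C(=O)C=C7OCc9ccccc9 | intermediate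
16 | 8-bromo-3,5,7,3',4'-penta-O-benzylepicatechin | c1c(OCc9ccccc9)c(Br)c2c(c1OCc9ccccc9)C[C@@H](OCc9ccccc9)[C@@H](c8ccc(OCc9ccccc9)c(OCc9ccccc9)c8)O2 | intermediate
17 | 8-bromo-3,5,7,3',4'-penta-O-benzylepicatechin-6-carbaldehyde | O=Cc5c(OCc9ccccc9)c(Br)c6c(c5OCc9ccccc9)C[C@@H](OCc9ccccc9)[C@@H](c8ccc(OCc9ccccc9)c(OCc9ccccc9)c8)O6 | intermediate
18 | 3',4'-dihydroxyacetophenone | CC(=O)c1ccc(O)c(O)c1 | starting material
19 | 3',4'-bis(benzyloxy)acetophenone | CC(=O)c8ccc(OCc9ccccc9)c(OCc9ccccc9)c8 | intermediate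
20 | (E)-chalcone: 1-[3,4-bis(benzyloxy)phenyl]-3-(8-bromo-penta-O-benzylepicatechin-6-yl)prop-2-en-1-one | O=C(/C=C/c5c(OCc9ccccc9)c(Br)c6c(c5OCc9ccccc9)C[C@@H](OCc9ccccc9)[C@@H](c8ccc(OCc9ccccc9)c(OCc9ccccc9)c8)O6)c8ccc(OCc9ccccc9)c(OCc9ccccc9)c8 | intermediate
21 | (2R,3S)-2,3-epoxy ketone of 20 (trans; future C3 R, C4 S) | O=C(c8ccc(OCc9ccccc9)c(OCc9ccccc9)c8)[C@@H]1O[C@H]1c5c(OCc9ccccc9)c(Br)c6c(c5OCc9ccccc9)C[C@@H](OCc9ccccc9)[C@@H](c8ccc(OCc9ccccc9)c(OCc9ccccc9)c8)O6 | intermediate
22 | (1S,2S,3S)-2,3-epoxypropan-1-ol (anti epoxy alcohol) | O[C@@H](c8ccc(OCc9ccccc9)c(OCc9ccccc9)c8)[C@@H]1O[C@H]1c5c(OCc9ccccc9)c(Br)c6c(c5OCc9ccccc9)C[C@@H](OCc9ccccc9)[C@@H](c8ccc(OCc9ccccc9)c(OCc9ccccc9)c8)O6 | intermediate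
23 | (1S,2R,3S)-1-(tert-butyldimethylsilyloxy)-2,3-epoxypropane (silyl ether of 22) | CC(C)(C)[Si](C)(C)O[C@@H](c8ccc(OCc9ccccc9)c(OCc9ccccc9)c8)[C@@H]1O[C@H]1c5c(OCc9ccccc9)c(Br)c6c(c5OCc9ccccc9)C[C@@H](OCc9ccccc9)[C@@H](c8ccc(OCc9ccccc9)c(OCc9ccccc9)c8)O6 | intermediate
24 | ethynyltrimethylsilane | C#C[Si](C)(C)C | starting material
25 | lithium trimethylsilylacetylide | [Li]C#C[Si](C)(C)C | intermediate
26 | (1S,2R,3S)-1-[3,4-bis(benzyloxy)phenyl]-3-(8-bromo-penta-O-benzylepicatechin-6-yl)-1-(tert-butyldimethylsilyloxy)-5-(trimethylsilyl)pent-4-yn-2-ol | C[Si](C)(C)C#C[C@H](c5c(OCc9ccccc9)c(Br)c6c(c5OCc9ccccc9)C[C@@H](OCc9ccccc9)[C@@H](c8ccc(OCc9ccccc9)c(OCc9ccccc9)c8)O6)[C@@H](O)[C@@H](O[Si](C)(C)C(C)(C)C)c8ccc(OCc9ccccc9)c(OCc9ccccc9)c8 | intermediate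
27 | (1S,2R,3S)-2-O-benzyl ether of 26 | C[Si](C)(C)C#C[C@H](c5c(OCc9ccccc9)c(Br)c6c(c5OCc9ccccc9)C[C@@H](OCc9ccccc9)[C@@H](c8ccc(OCc9ccccc9)c(OCc9ccccc9)c8)O6)[C@@H](OCc9ccccc9)[C@@H](O[Si](C)(C)C(C)(C)C)c8ccc(OCc9ccccc9)c(OCc9ccccc9)c8 | intermediate
28 | (1S,2R,3R)-terminal alkyne (C-desilylated 27) | C#C[C@H](c5c(OCc9ccccc9)c(Br)c6c(c5OCc9ccccc9)C[C@@H](OCc9ccccc9)[C@@H](c8ccc(OCc9ccccc9)c(OCc9ccccc9)c8)O6)[C@@H](OCc9ccccc9)[C@@H](O[Si](C)(C)C(C)(C)C)c8ccc(OCc9ccccc9)c(OCc9ccccc9)c8 | intermediate
29 | lithium acetylide of 28 | [Li]C#C[C@H](c5c(OCc9ccccc9)c(Br)c6c(c5OCc9ccccc9)C[C@@H](OCc9ccccc9)[C@@H](c8ccc(OCc9ccccc9)c(OCc9ccccc9)c8)O6)[C@@H](OCc9ccccc9)[C@@H](O[Si](C)(C)C(C)(C)C)c8ccc(OCc9ccccc9)c(OCc9ccccc9)c8 | intermediate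
30 | lithium ynolate from 29 | [Li]OC#C[C@H](c5c(OCc9ccccc9)c(Br)c6c(c5OCc9ccccc9)C[C@@H](OCc9ccccc9)[C@@H](c8ccc(OCc9ccccc9)c(OCc9ccccc9)c8)O6)[C@@H](OCc9ccccc9)[C@@H](O[Si](C)(C)C(C)(C)C)c8ccc(OCc9ccccc9)c(OCc9ccccc9)c8 | intermediate
31 | triisopropylsilyl ynol ether (fragment 2; C2 S, C3 R, C4 R) | CC(C)[Si](C(C)C)(C(C)C)OC#C[C@H](c5c(OCc9ccccc9)c(Br)c6c(c5OCc9ccccc9)C[C@@H](OCc9ccccc9)[C@@H](c8ccc(OCc9ccccc9)c(OCc9ccccc9)c8)O6)[C@@H](OCc9ccccc9)[C@@H](O[Si](C)(C)C(C)(C)C)c8ccc(OCc9ccccc9)c(OCc9ccccc9)c8 | intermediate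
32 | vinylketene from 15 (flavan trans to the ketene carbon) | c9ccccc9COc1cc(OCc9ccccc9)c2c(c1)O[C@H](c8ccc(OCc9ccccc9)c(OCc9ccccc9)c8)[C@H](OCc9ccccc9)[C@H]2/C=C(/C=C=O)OCc9ccccc9 | intermediate
33 | 4-alkenyl-3-silyloxycyclobutenone, the [2+2] adduct (both epimers at the ring sp3 carbon) | c9ccccc9COc1cc(OCc9ccccc9)c2c(c1)O[C@H](c8ccc(OCc9ccccc9)c(OCc9ccccc9)c8)[C@H](OCc9ccccc9)[C@H]2/C=C(OCc9ccccc9)/C7C(=O)C([C@H](c5c(OCc9ccccc9)c(Br)c6c(c5OCc9ccccc9)C[C@@H](OCc9ccccc9)[C@@H](c8ccc(OCc9ccccc9)c(OCc9ccccc9)c8)O6)[C@@H](OCc9ccccc9)[C@@H](O[Si](C)(C)C(C)(C)C)c8ccc(OCc9ccccc9)c(OCc9ccccc9)c8)=C7O[Si](C(C)C)(C(C)C)C(C)C | intermediate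
34 | dienylketene (alkenyl group cis to the ketene) | c9ccccc9COc1cc(OCc9ccccc9)c2c(c1)O[C@H](c8ccc(OCc9ccccc9)c(OCc9ccccc9)c8)[C@H](OCc9ccccc9)[C@H]2/C=C(OCc9ccccc9)/C=C(O[Si](C(C)C)(C(C)C)C(C)C)\C([C@H](c5c(OCc9ccccc9)c(Br)c6c(c5OCc9ccccc9)C[C@@H](OCc9ccccc9)[C@@H](c8ccc(OCc9ccccc9)c(OCc9ccccc9)c8)O6)[C@@H](OCc9ccccc9)[C@@H](O[Si](C)(C)C(C)(C)C)c8ccc(OCc9ccccc9)c(OCc9ccccc9)c8)=C=O | intermediate
35 | cyclohexa-2,4-dienone (both epimers at the ring sp3 carbon) | c9ccccc9COc1cc(OCc9ccccc9)c2c(c1)O[C@H](c8ccc(OCc9ccccc9)c(OCc9ccccc9)c8)[C@H](OCc9ccccc9)[C@H]2C7C(=O)C([C@H](c5c(OCc9ccccc9)c(Br)c6c(c5OCc9ccccc9)C[C@@H](OCc9ccccc9)[C@@H](c8ccc(OCc9ccccc9)c(OCc9ccccc9)c8)O6)[C@@H](OCc9ccccc9)[C@@H](O[Si](C)(C)C(C)(C)C)c8ccc(OCc9ccccc9)c(OCc9ccccc9)c8)=C(O[Si](C(C)C)(C(C)C)C(C)C)C=C7OCc9ccccc9 | intermediate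
36 | middle ring A phenol (O5 free, O7 benzyl, O8a triisopropylsilyl, ring C open) | c9ccccc9COc1cc(OCc9ccccc9)c2c(c1)O[C@H](c8ccc(OCc9ccccc9)c(OCc9ccccc9)c8)[C@H](OCc9ccccc9)[C@H]2c3c(OCc9ccccc9)cc(O[Si](C(C)C)(C(C)C)C(C)C)c(c3O)[C@H](c5c(OCc9ccccc9)c(Br)c6c(c5OCc9ccccc9)C[C@@H](OCc9ccccc9)[C@@H](c8ccc(OCc9ccccc9)c(OCc9ccccc9)c8)O6)[C@@H](OCc9ccccc9)[C@@H](O[Si](C)(C)C(C)(C)C)c8ccc(OCc9ccccc9)c(OCc9ccccc9)c8 | intermediate
37 | O5-benzyl ether of 36 | c9ccccc9COc1cc(OCc9ccccc9)c2c(c1)O[C@H](c8ccc(OCc9ccccc9)c(OCc9ccccc9)c8)[C@H](OCc9ccccc9)[C@H]2c3c(OCc9ccccc9)cc(O[Si](C(C)C)(C(C)C)C(C)C)c(c3OCc9ccccc9)[C@H](c5c(OCc9ccccc9)c(Br)c6c(c5OCc9ccccc9)C[C@@H](OCc9ccccc9)[C@@H](c8ccc(OCc9ccccc9)c(OCc9ccccc9)c8)O6)[C@@H](OCc9ccccc9)[C@@H](O[Si](C)(C)C(C)(C)C)c8ccc(OCc9ccccc9)c(OCc9ccccc9)c8 | intermediate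
38 | seco-trimer with free C8a phenol and free C2 hydroxyl | c9ccccc9COc1cc(OCc9ccccc9)c2c(c1)O[C@H](c8ccc(OCc9ccccc9)c(OCc9ccccc9)c8)[C@H](OCc9ccccc9)[C@H]2c3c(OCc9ccccc9)cc(O)c(c3OCc9ccccc9)[C@H](c5c(OCc9ccccc9)c(Br)c6c(c5OCc9ccccc9)C[C@@H](OCc9ccccc9)[C@@H](c8ccc(OCc9ccccc9)c(OCc9ccccc9)c8)O6)[C@@H](OCc9ccccc9)[C@@H](O)c8ccc(OCc9ccccc9)c(OCc9ccccc9)c8 | intermediate
39 | pentadeca-O-benzyl 8-bromo trimer, epicatechin-(4β→6)-epicatechin-(4β→6)-8-bromoepicatechin | c9ccccc9COc1cc(OCc9ccccc9)c2c(c1)O[C@H](c8ccc(OCc9ccccc9)c(OCc9ccccc9)c8)[C@H](OCc9ccccc9)[C@H]2c3c(OCc9ccccc9)cc4c(c3OCc9ccccc9)[C@H](c5c(OCc9ccccc9)c(Br)c6c(c5OCc9ccccc9)C[C@@H](OCc9ccccc9)[C@@H](c8ccc(OCc9ccccc9)c(OCc9ccccc9)c8)O6)[C@@H](OCc9ccccc9)[C@@H](c8ccc(OCc9ccccc9)c(OCc9ccccc9)c8)O4 | intermediate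
40 | epicatechin-(4β→6)-epicatechin-(4β→6)-epicatechin (CNP0163146.2) | Oc1cc(O)c2c(c1)O[C@H](c1ccc(O)c(O)c1)[C@H](O)[C@H]2c1c(O)cc2c(c1O)[C@H](c1c(O)cc3c(c1O)C[C@@H](O)[C@@H](c1ccc(O)c(O)c1)O3)[C@@H](O)[C@@H](c1ccc(O)c(O)c1)O2 | target

## Step count and least certain steps

Total: 24 steps. Longest linear sequence: 17 steps (1, 2, 9, 10, 12–24) from (−)-epicatechin.

**Step 20 (key step).** The bimolecular [2+2] between two very large partners may be slow, so that vinylketene 32 dimerises or is trapped by the phenol being formed. A 3-alkoxycyclobutenone may also need temperatures at which the siloxyalkyne undergoes a 1,3-silyl shift to a silylketene, and the six-electron closure next to the flavan substituent is crowded. Fallback (known Lewis-acid flavan coupling with bromine blocking; sets out from 16 and 4, returns at 40): 16 is oxidised with DDQ and 2-ethoxyethanol to 8-bromo-(4β)-4-(2-ethoxyethoxy)-penta-O-benzylepicatechin F1. F1 is coupled with an excess of 16 under Me3SiOTf at low temperature to the 4β→6 dibromo dimer F2, whose only free nucleophilic carbon is C6 of its upper half. F2 is coupled with 4 under Me3SiOTf to the pentadecabenzyl dibromo trimer F3, and hydrogenolysis over Pd(OH)2 on carbon with Et3N gives 40.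

**Step 16.** The epoxide carbon C4 is benzylic to a 2,4,6-trioxygenated ring, so the C–O bond may ionise before the acetylide arrives. Likely consequences are loss of clean inversion (front-side delivery or a mixture at C4), a 1,2-hydride shift to a ketone, or fluoride transfer from boron. Fallback (SN1 substitution steered by a participating ester, as with 3-O-acyl groups in flavan C4 chemistry; sets out from 23, returns at 26): 23 is opened with methanol under pyridinium tosylate to the stable C4 methyl ether with free O3, F4 (C4 mixture). O3 is acylated with pivaloyl chloride to F5. F5 is ionised with BF3·OEt2 in the presence of K[Me3SiC≡CBF3], the pivalate covering the O3 face so that the alkynyl group enters anti to it, giving alkynyl pivalate F6. i-Bu2AlH removes the pivalate to give 26.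

**Step 13 (and the life of epoxide 21 through steps 14 and 15).** Hydroperoxide addition to the hindered, electron-rich enone may be slow. The epoxide may also open at C4 on silica, with zinc salts, or by hydride during the reduction. Fallback (epoxide made by C–C bond formation; sets out from 19 and 17, returns at 21): 19 is α-chlorinated to 2-chloro-1-[3,4-bis(benzyloxy)phenyl]ethanone F7. An asymmetric Darzens condensation of F7 with aldehyde 17 under a cinchona-derived quaternary ammonium phase-transfer catalyst and LiOH gives trans-epoxy ketone 21 directly; if 21 proves too labile to store, it is reduced and silylated without purification.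

**Step 8.** Benzyl ethynyl ether 12 may rearrange sigmatropically, or ketene 14 may dimerise, before the cycloaddition. Fallback (sets out from 7, returns at 15): the ketene from 7 is trapped with commercial ethoxyacetylene to the 3-ethoxycyclobutenone F8. The ethoxy group is then exchanged by acid-catalysed vinylogous transetherification with benzyl alcohol 8 under strictly anhydrous conditions to give 15. Water must be excluded, because hydrolysis to the dione and re-etherification would move the double bond next to the flavan.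

**Step 23.** The oxyphosphonium salt at C2 is benzylic to a 3,4-dialkoxyphenyl ring and may ionise, which would erode the inversion and give the 2,3-trans epimer. Fallback (reductive etherification; sets out from 37, returns at 39): the alkyl silyl ether of 37 is removed selectively with HF·pyridine to alcohol F9, and the C2 carbinol is oxidised with a hypervalent iodine reagent to aryl ketone F10. Bu4NF frees the C8a phenol, which closes onto the ketone to give the 2-hydroxyflavan hemiketal F11. Et3SiH with BF3·OEt2 at −78 °C reduces the cyclic oxocarbenium ion, hydride entering trans to the C3 benzyloxy group, to give the 2,3-cis flavan 39.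

## Further compounds

F1 | step 20 | 8-bromo-(4β)-4-(2-ethoxyethoxy)-3,5,7,3',4'-penta-O-benzylepicatechin | c1c(OCc9ccccc9)c(Br)c2c(c1OCc9ccccc9)[C@H](OCCOCC)[C@@H](OCc9ccccc9)[C@@H](c8ccc(OCc9ccccc9)c(OCc9ccccc9)c8)O2
F2 | step 20 | [8-bromo-penta-O-benzylepicatechin]-(4β→6)-[8-bromo-penta-O-benzylepicatechin] | c1c(OCc9ccccc9)c(Br)c2c(c1OCc9ccccc9)[C@H](c5c(OCc9ccccc9)c(Br)c6c(c5OCc9ccccc9)C[C@@H](OCc9ccccc9)[C@@H](c8ccc(OCc9ccccc9)c(OCc9ccccc9)c8)O6)[C@@H](OCc9ccccc9)[C@@H](c8ccc(OCc9ccccc9)c(OCc9ccccc9)c8)O2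
F3 | step 20 | pentadeca-O-benzyl trimer with bromine on C8 of the middle and lower units | c9ccccc9COc1cc(OCc9ccccc9)c2c(c1)O[C@H](c8ccc(OCc9ccccc9)c(OCc9ccccc9)c8)[C@H](OCc9ccccc9)[C@H]2c3c(OCc9ccccc9)c(Br)c4c(c3OCc9ccccc9)[C@H](c5c(OCc9ccccc9)c(Br)c6c(c5OCc9ccccc9)C[C@@H](OCc9ccccc9)[C@@H](c8ccc(OCc9ccccc9)c(OCc9ccccc9)c8)O6)[C@@H](OCc9ccccc9)[C@@H](c8ccc(OCc9ccccc9)c(OCc9ccccc9)c8)O4
F4 | step 16 | C4 methyl ether with free O3 and silylated O2 (C4 mixture) | COC(c5c(OCc9ccccc9)c(Br)c6c(c5OCc9ccccc9)C[C@@H](OCc9ccccc9)[C@@H](c8ccc(OCc9ccccc9)c(OCc9ccccc9)c8)O6)[C@@H](O)[C@@H](O[Si](C)(C)C(C)(C)C)c8ccc(OCc9ccccc9)c(OCc9ccccc9)c8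
F5 | step 16 | O3-pivalate of F4 | COC(c5c(OCc9ccccc9)c(Br)c6c(c5OCc9ccccc9)C[C@@H](OCc9ccccc9)[C@@H](c8ccc(OCc9ccccc9)c(OCc9ccccc9)c8)O6)[C@@H](OC(=O)C(C)(C)C)[C@@H](O[Si](C)(C)C(C)(C)C)c8ccc(OCc9ccccc9)c(OCc9ccccc9)c8
F6 | step 16 | O3-pivalate of 26 | C[Si](C)(C)C#C[C@H](c5c(OCc9ccccc9)c(Br)c6c(c5OCc9ccccc9)C[C@@H](OCc9ccccc9)[C@@H](c8ccc(OCc9ccccc9)c(OCc9ccccc9)c8)O6)[C@@H](OC(=O)C(C)(C)C)[C@@H](O[Si](C)(C)C(C)(C)C)c8ccc(OCc9ccccc9)c(OCc9ccccc9)c8
F7 | step 13 | 2-chloro-1-[3,4-bis(benzyloxy)phenyl]ethanone | O=C(CCl)c8ccc(OCc9ccccc9)c(OCc9ccccc9)c8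
F8 | step 8 | 3-ethoxy-4-[(4β)-penta-O-benzylepicatechin-4-yl]cyclobut-2-enone (both ring epimers) | c9ccccc9COc1cc(OCc9ccccc9)c2c(c1)O[C@H](c8ccc(OCc9ccccc9)c(OCc9ccccc9)c8)[C@H](OCc9ccccc9)[C@H]2C7C(=O)C=C7OCC
F9 | step 23 | 37 with free C2 hydroxyl and intact aryl silyl ether | c9ccccc9COc1cc(OCc9ccccc9)c2c(c1)O[C@H](c8ccc(OCc9ccccc9)c(OCc9ccccc9)c8)[C@H](OCc9ccccc9)[C@H]2c3c(OCc9ccccc9)cc(O[Si](C(C)C)(C(C)C)C(C)C)c(c3OCc9ccccc9)[C@H](c5c(OCc9ccccc9)c(Br)c6c(c5OCc9ccccc9)C[C@@H](OCc9ccccc9)[C@@H](c8ccc(OCc9ccccc9)c(OCc9ccccc9)c8)O6)[C@@H](OCc9ccccc9)[C@@H](O)c8ccc(OCc9ccccc9)c(OCc9ccccc9)c8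
F10 | step 23 | C2 aryl ketone from F9 | c9ccccc9COc1cc(OCc9ccccc9)c2c(c1)O[C@H](c8ccc(OCc9ccccc9)c(OCc9ccccc9)c8)[C@H](OCc9ccccc9)[C@H]2c3c(OCc9ccccc9)cc(O[Si](C(C)C)(C(C)C)C(C)C)c(c3OCc9ccccc9)[C@H](c5c(OCc9ccccc9)c(Br)c6c(c5OCc9ccccc9)C[C@@H](OCc9ccccc9)[C@@H](c8ccc(OCc9ccccc9)c(OCc9ccccc9)c8)O6)[C@@H](OCc9ccccc9)C(=O)c8ccc(OCc9ccccc9)c(OCc9ccccc9)c8
F11 | step 23 | 2-hydroxyflavan hemiketal of the middle unit (C2 mixture) | c9ccccc9COc1cc(OCc9ccccc9)c2c(c1)O[C@H](c8ccc(OCc9ccccc9)c(OCc9ccccc9)c8)[C@H](OCc9ccccc9)[C@H]2c3c(OCc9ccccc9)cc4c(c3OCc9ccccc9)[C@H](c5c(OCc9ccccc9)c(Br)c6c(c5OCc9ccccc9)C[C@@H](OCc9ccccc9)[C@@H](c8ccc(OCc9ccccc9)c(OCc9ccccc9)c8)O6)[C@@H](OCc9ccccc9)C(O)(c8ccc(OCc9ccccc9)c(OCc9ccccc9)c8)O4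
A1 | alternative 1 | tridecabenzyl 8-bromo trimer with free C3 hydroxyls on the upper and middle units | c9ccccc9COc1cc(OCc9ccccc9)c2c(c1)O[C@H](c8ccc(OCc9ccccc9)c(OCc9ccccc9)c8)[C@H](O)[C@H]2c3c(OCc9ccccc9)cc4c(c3OCc9ccccc9)[C@H](c5c(OCc9ccccc9)c(Br)c6c(c5OCc9ccccc9)C[C@@H](OCc9ccccc9)[C@@H](c8ccc(OCc9ccccc9)c(OCc9ccccc9)c8)O6)[C@@H](O)[C@@H](c8ccc(OCc9ccccc9)c(OCc9ccccc9)c8)O4
A2 | alternative 2 | upper–middle dimer carrying a dimethyl trihydroxyisophthalate (lower ring A) on C4 of the middle unit | c9ccccc9COc1cc(OCc9ccccc9)c2c(c1)O[C@H](c8ccc(OCc9ccccc9)c(OCc9ccccc9)c8)[C@H](OCc9ccccc9)[C@H]2c3c(OCc9ccccc9)cc4c(c3OCc9ccccc9)[C@H](c5c(O)c(C(=O)OC)c(O)c(C(=O)OC)c5O)[C@@H](OCc9ccccc9)[C@@H](c8ccc(OCc9ccccc9)c(OCc9ccccc9)c8)O4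
A3 | alternative 2 | dimethyl 3-oxoglutarate | COC(=O)CC(=O)CC(=O)OC
A4 | alternative 3 | middle-unit lactol (anomer mixture) with trans C3 benzyloxy and C4 aryl groups | c9ccccc9COc1cc(OCc9ccccc9)c2c(c1)O[C@H](c8ccc(OCc9ccccc9)c(OCc9ccccc9)c8)[C@H](OCc9ccccc9)[C@H]2c3c(OCc9ccccc9)cc4c(c3OCc9ccccc9)[C@H](c5c(OCc9ccccc9)c(Br)c6c(c5OCc9ccccc9)C[C@@H](OCc9ccccc9)[C@@H](c8ccc(OCc9ccccc9)c(OCc9ccccc9)c8)O6)[C@@H](OCc9ccccc9)C(O)O4
A5 | alternative 3 | benzyloxyacetaldehyde | O=CCOCc1ccccc1
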